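The runs are calculated for substances that don't exist, noise included.

The south-east run showed left-handed substrate falling as left-handed product rose, the two summing to 49.1% at 25.0 min, so I took the left-handed substrate as what reacts.

| setting | south-east | zeta | alpha |
|---|---|---|---|
| left-handed substrate | 44 mM | 29 mM | 29 mM |
| right-handed substrate | 44 mM | 29 mM | 29 mM |
| solid reagent | 23.2 mM | 23.2 mM | 23.2 mM |
| free catalyst | 4.3 mM | 4.3 mM | 4.3 mM |
| impurity | 1.8 mM | 1.8 mM | 1.8 mM |
| temperature | 10 °C |  |  |
| remark | run made earlier | at 10 °C until 25 min, from then on at 30 °C | at 30 °C throughout |
| time |  | 80 min | 40 min |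

south-east run (percent of the left-handed substrate and right-handed substrate together charged)

| time / min | left-handed product / % | left-handed substrate / % |
|---|---|---|
| 2.00 | 0.5 | 48.9 |
| 6.00 | 4.5 | 44.7 |
| 12.0 | 10.0 | 39.0 |
| 15.0 | 12.9 | 36.2 |
| 25.0 | 18.2 | 30.9 |

(readings scatter by 0.5 percentage points)

1. which one finishes higher in amount of left-handed product, in percent of the left-handed substrate and right-handed substrate together charged ("neither" within 2 percentage points) (zeta / alpha / neither)
2. amount of left-handed product at the end, in percent of the left-handed substrate and right-handed substrate together charged, zeta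
3. amount of left-handed product at the end, in percent of the left-handed substrate and right-handed substrate together charged, alpha

- free catalyst is single-handed; left-handed substrate and right-handed substrate are mirror images of each other, charged as a racemate, each of them at the stated concentration
- given per volume of solution although it is solid: solid reagent
- what was read earlier has a scatter of 0.5 percentage points, one standard deviation
- at the start none of the solid reagent is in solution
- the earlier runs do not show what temperature does; that part of a forecast is a guess

But zeta and alpha each held 23.2 mM of solid reagent against 29 mM of left-handed substrate, so I treated the reagent as the limiting reagent, one per product. That gave 40.0% as the ceiling: the smaller of reagent and left-handed substrate charged, over both substrates charged.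

Would the flasks reach it? I replaced the south-east curve by its mean, 18.2% of 88.0 mM in 25.0 min, which gave 0.641 mM min⁻¹. At that pace 23.2 mM took 36.2 min, less than alpha's 40 min. But the pace was falling by the last readings, and temperature was a guess, so I expected both flasks just under the ceiling, and neither ahead.

The forecast said neither, with zeta at 34.5% (29% to 38%) and alpha at 33% (24% to 38%), on a cap of 37% where mine stood at 40.0%: “I expect both near the cap, with alpha perhaps slightly lower.”

The flasks gave neither: zeta 38.8%, alpha 38.0%.

    free catalyst + left-handed substrate ⇌ catalyst intermediate A (K = 31.9 M⁻¹, k = 3340 M⁻¹ min⁻¹, Ea = 45.0 kJ mol⁻¹, ΔH = 2.00 kJ mol⁻¹)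
    solid reagent ⇌ partner, rate k2*(cs2 - [partner]) while solid is left; crystals form when [partner] > cs2 (solubility = 26.0 mM, k = 0.165 min⁻¹)
    partner + catalyst intermediate B → free catalyst + right-handed product (k = 2.17 M⁻¹ min⁻¹, Ea = 42.0 kJ mol⁻¹)
    partner + catalyst intermediate A → free catalyst + left-handed product (k = 59.1 M⁻¹ min⁻¹, Ea = 42.0 kJ mol⁻¹)
    free catalyst + impurity → spent catalyst (k = 4200 M⁻¹ min⁻¹, Ea = 37.0 kJ mol⁻¹)
    free catalyst + right-handed substrate ⇌ catalyst intermediate B (K = 13.9 M⁻¹, k = 1470 M⁻¹ min⁻¹, Ea = 45.0 kJ mol⁻¹, ΔH = −8.00 kJ mol⁻¹)
    (constants at 10 °C)

Alpha's reagent balanced at the ceiling: its left-handed product, 0.887% of right-handed product and 0.618 mM of partner still dissolved, with solid reagent at 0%, made 40.0% against 40.0%. The main reason alpha came so near was the backward run from catalyst intermediate B to free catalyst and right-handed substrate: with that run struck out, alpha gave 0.559% of left-handed product.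

With 58 mM of solid reagent in a neighbour of alpha, the smaller charge was the left-handed substrate, so the ceiling moved to 50.0%. That flask gave 50.0%.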